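(The runs come from a simulation for substances that don't exist, and the scatter is random.)

**Two questions.** Two questions stand on this flask, and one balance answers both. G is the monomer, E the initiator, Z the monomer in chains; Q and X are further species.

| flask | G | Q | X | E | remark | time |
|---|---|---|---|---|---|---|
| beta | 2.2 M (fed, over 1.0 min) | 0.033 M | 0.22 M | 160 mM | run made earlier; the fed solution adds 0.50 times the starting volume |  |
| delta | 2.2 M (fed, over 1.0 min) | 0.050 M | 0.22 M | 160 mM | run made earlier; the fed solution adds 0.50 times the starting volume |  |
| gamma | 2.2 M (fed, over 1.0 min) | 0.066 M | 0.22 M | 80 mM | run made earlier; the fed solution adds 0.50 times the starting volume |  |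
| flask | 2.2 M (fed, over 1.0 min) | 0.0660 M | 0.220 M | 160 mM | the fed solution adds 0.50 times the starting volume | 12 min |

| run | time / min | Z / % | G / % |
|---|---|---|---|
| beta | 0.417 | 9.3 | 30.5 |
| beta | 1.00 | 25.9 | 68.3 |
| beta | 2.00 | 51.8 | 40.8 |
| beta | 3.00 | 65.6 | 26.2 |
| beta | 4.00 | 75.1 | 15.1 |
| beta | 6.00 | 83.9 | 5.9 |
| beta | 8.00 | 87.1 | 2.7 |
| delta | 1.00 | 24.8 | 68.0 |
| delta | 2.00 | 50.2 | 40.8 |
| delta | 3.00 | 65.9 | 25.1 |
| delta | 4.00 | 74.3 | 15.7 |
| delta | 5.00 | 79.5 | 9.3 |
| delta | 6.00 | 83.1 | 6.8 |
| delta | 8.00 | 86.9 | 2.8 |
| gamma | 1.33 | 19.5 | 71.7 |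
| gamma | 3.00 | 42.6 | 47.6 |
| gamma | 4.00 | 51.2 | 39.7 |
| gamma | 6.00 | 63.9 | 25.9 |
| gamma | 8.00 | 70.9 | 18.5 |

(readings scatter by 0.5 percentage points)

- charges are per starting volume, the dose included; the dosed solution carries all of it
- the average divides the monomer in chains by the number of chains begun, living and dead together
- the earlier runs were read with a standard deviation of 0.5 percentage points
- the earlier runs do not show the number of chains; that part of a forecast is a guess
- percentages count the whole charge, also what has not yet gone in

- whether the average number of monomer units in a chain (chains begun, living or dead) reaches 20 by 12 min (yes / no)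
- average number of monomer units in a chain (chains begun, living or dead) at 12 min

**The balance.** The runs read a shortfall in G. At 8.00 min the beta run reads Z plus G short of the charge by 0.224 M, and the gamma run at 8.00 min reads 0.233 M. Both readings lie near the 0.22 M of X charged, so this reckoning takes X to remove G one to one. The number of chains is not shown by the runs, so one chain per E is an assumption here. The average counts dead chains too, so a stopped chain stays in the count. This gives the length budget B, the G charge less the X charge, divided by the E charge, a net monomer-to-initiator ratio. For this flask B is 12.4. G in the beta run already reads 2.7% at 8.00 min, and this flask runs to 12 min.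

**Turned round.** A yes at 20 units on 160 mM of chains asks for 3.20 M of G in chains, more than the 2.2 M charged. The net G reaches 20 units over 99.0 mM of chains begun, fewer than the E charged. B stands at 62.0% of the length wanted.

**The forecast.** The forecast says no, with 12.3 in a range of 7 to 15, on the ground “If every E starts one chain”, a value below the B of this reckoning.

**Result.** The flask gives no, with an average of 12.3 at 12 min. By then D, the product of X with G, holds 9.93% of the G charged. Below, L is the living end and J a species formed on the way.

    G + E → L + Z (k = 0.264 M⁻¹ s⁻¹)
    G + L → Z + L, rate k2*[L]*[G] (k = 0.0789 M⁻¹ s⁻¹)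
    L + Q → J (k = 0.0224 M⁻¹ s⁻¹)
    X + G → D (k = 0.0300 M⁻¹ s⁻¹)

**Second flask.** With X cut to 0.088 M, B becomes 13.2, and that flask gives 13.1.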